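## Retrosynthetic overview (flavanone numbering)

1. The target comes from its 4'-O-(1,1-dimethylallyl) ether by aromatic Claisen rearrangement. This ether protects the phenol through the whole route and supplies the 5'-prenyl group.
2. Rings C and A come from one thermal [5+1] union. One partner is a chiral β-hydroxy keto-ylide (C2–C3–C4–C4a, carrying ring B). The other is symmetric di-tert-butyl 2,4-diprenyl-3-oxoglutarate (C8a–C8–C7–C6–C5), a double acylketene precursor.
3. Ring order: ring B is bought as vanillin. Ring C closes first, by OH capture of the first acylketene and an intramolecular ester Wittig reaction that makes C4a=C8a. Ring A closes second in the same flask, by the second acylketene and a 6π closure of C4a–C5.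
4. The C2 stereocentre comes from a catalytic asymmetric acetate Mukaiyama aldol on the aldehyde. Its C–O bond is never broken afterwards.
5. The ylide comes from the aldol ester and Ph3P=CH2. The five-carbon unit comes from double prenylation of di-tert-butyl 3-oxoglutarate.

Assumption: the SMILES centre is read as (2S), 5 and 11 are taken as catalogue items, and the two epimerisable centres flanking the ketone in 13 to 17 are carried as mixtures because aromatisation erases them.

## Route

Step 1
Reactants: 1 vanillin; 2 3-chloro-3-methylbut-1-yne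
Product: 3 3-methoxy-4-[(2-methylbut-3-yn-2-yl)oxy]benzaldehyde
Conditions: DBU (1.3 equiv), CuCl2·2H2O (1 mol%), MeCN, 0 °C → rt
Reagents that add atoms: 3-chloro-3-methylbut-1-yne, CC(C)(Cl)C#C
Why: Copper-catalysed propargylic etherification: the tertiary propargylic chloride is activated through its copper acetylide and captured at oxygen by the DBU phenoxide, so the hindered tertiary aryl ether forms and no stereocentre is involved.

Step 2
Reactants: 3 3-methoxy-4-[(2-methylbut-3-yn-2-yl)oxy]benzaldehyde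
Product: 4 3-methoxy-4-[(2-methylbut-3-en-2-yl)oxy]benzaldehyde
Conditions: H2 (1 atm), 5% Pd/CaCO3 poisoned with Pb(OAc)2, quinoline, EtOAc, rt, stopped after 1 equiv H2
Reagents that add atoms: none
Why: Lindlar semi-hydrogenation stops at the terminal alkene and leaves the aldehyde and the aryl ether untouched.

Step 3
Reactants: 4 3-methoxy-4-[(2-methylbut-3-en-2-yl)oxy]benzaldehyde; 5 tert-butyl[(1-methoxyethenyl)oxy]dimethylsilane
Product: 7 methyl (3S)-3-hydroxy-3-{3-methoxy-4-[(2-methylbut-3-en-2-yl)oxy]phenyl}propanoate, via trichlorosilyl aldolate 6 (not isolated)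
Conditions: SiCl4 (1.5 equiv), (S,S)-bisphosphoramide (two N,N'-dimethyl-1,1'-binaphthyl-2,2'-diamine phosphoric triamide units joined by a MeN(CH2)5NMe tether, 5 mol%), i-Pr2NEt (10 mol%), CH2Cl2, −78 °C, 3 h; then sat. aq. NaHCO3, 0 °C
Reagents that add atoms: tert-butyl[(1-methoxyethenyl)oxy]dimethylsilane, C=C(OC)O[Si](C)(C)C(C)(C)C
Why: Lewis-base-activated SiCl4 Mukaiyama acetate aldol: the chiral phosphoramide-bound trichlorosilyl cation binds the aromatic aldehyde and the ketene acetal adds through an open transition state to the Si face, setting (S) at the future C2 (sense assigned by analogy, to be confirmed on 7 by Mosher analysis, with the (R,R)-catalyst equally available), while −78 °C and the amine buffer spare the tertiary allyl ether.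

Step 4
Reactants: 7 methyl (3S)-3-hydroxy-3-{3-methoxy-4-[(2-methylbut-3-en-2-yl)oxy]phenyl}propanoate; 8 methyltriphenylphosphonium bromide
Product: 10 (4S)-4-hydroxy-4-{3-methoxy-4-[(2-methylbut-3-en-2-yl)oxy]phenyl}-1-(triphenyl-λ5-phosphanylidene)butan-2-one, via methylenetriphenylphosphorane 9 (not isolated)
Conditions: 8 (3.5 equiv), n-BuLi (3.4 equiv), THF, 0 °C, 30 min; add 7, 0 → 40 °C, 12 h; H2O work-up
Reagents that add atoms: methyltriphenylphosphonium bromide, C[P+](c1ccccc1)(c1ccccc1)c1ccccc1.[Br-]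
Why: Acylation of a non-stabilised ylide by an ester (transylidation): one equivalent of 9 takes the OH proton, one attacks the ester and one deprotonates the acylphosphonium ion, and because 9 is too weak a base to enolise the ester and the alkoxide cannot leave, the stereocentre is untouched.

Step 5
Reactants: 11 di-tert-butyl 3-oxopentanedioate; 12 1-bromo-3-methylbut-2-ene (prenyl bromide)
Product: 13 di-tert-butyl 2,4-bis(3-methylbut-2-en-1-yl)-3-oxopentanedioate (diastereomer mixture)
Conditions: NaH (1.05 equiv), THF, 0 °C, then 12 (1.0 equiv), rt; second NaH/12 cycle in the same flask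
Reagents that add atoms: 1-bromo-3-methylbut-2-ene, CC(C)=CCBr
Why: Sequential C-alkylation of a bis(β-keto ester): after the first prenylation the unsubstituted methylene is the more acidic and less hindered site, so the second prenyl group goes to C4 and not to C2.

Step 6
Reactants: 10 (4S)-4-hydroxy-4-{3-methoxy-4-[(2-methylbut-3-en-2-yl)oxy]phenyl}-1-(triphenyl-λ5-phosphanylidene)butan-2-one; 13 di-tert-butyl 2,4-bis(3-methylbut-2-en-1-yl)-3-oxopentanedioate
Product: 19 (2S)-5,7-dihydroxy-2-[4-hydroxy-3-methoxy-5-(3-methylbut-2-en-1-yl)phenyl]-6,8-bis(3-methylbut-2-en-1-yl)-2,3-dihydro-4H-chromen-4-one, via acylketene 14 (not isolated), via ester ylide 15 (not isolated), via dihydropyranone 16 (not isolated), via second acylketene 17 (not isolated), via reverse-prenyl ether flavanone 18 (not isolated)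
Conditions: 13 (1.2 equiv), degassed xylenes (0.05 M), 140 °C, Ar, about 6 h
Reagents that add atoms: none
Why: Proposed new method: at 140 °C the tert-butyl β-keto ester termini of 13 reversibly lose t-BuOH to give acylketenes (the chemistry behind transacetoacetylation with tert-butyl acetoacetate); 14 is captured by the C2–OH of 10 to give 15, whose stabilised ylide carbon olefinates the new ester carbonyl in a six-membered intramolecular Wittig reaction (closest precedent: the ester-carbonyl Wittig closures used for chromones and benzofurans; direct ylide attack on the ketene followed by oxa-Michael closure would converge on the same ring), closing ring C as 16 without breaking the C2–O bond, so (S) is retained; the second ester then gives 17, whose enol form is a dienylketene that undergoes 6π-electrocyclisation and tautomerisation (the terminating events of a Danheiser benzannulation) to close ring A as 18, with pyrone formation blocked because the C8a oxygen is already part of ring C; at the same temperature the 1,1-dimethylallyl aryl ether undergoes aromatic Claisen rearrangement to its only free ortho position, giving the 4'-OH and 5'-prenyl group of 19.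

## Compound list

1 | vanillin (4-hydroxy-3-methoxybenzaldehyde) | COc1cc(C=O)ccc1O | starting material
2 | 3-chloro-3-methylbut-1-yne | CC(C)(Cl)C#C | starting material
3 | 3-methoxy-4-[(2-methylbut-3-yn-2-yl)oxy]benzaldehyde | COc1cc(C=O)ccc1OC(C)(C)C#C | intermediate
4 | 3-methoxy-4-[(2-methylbut-3-en-2-yl)oxy]benzaldehyde | COc1cc(C=O)ccc1OC(C)(C)C=C | intermediate
5 | tert-butyl[(1-methoxyethenyl)oxy]dimethylsilane | C=C(OC)O[Si](C)(C)C(C)(C)C | starting material
6 | methyl (3S)-3-{3-methoxy-4-[(2-methylbut-3-en-2-yl)oxy]phenyl}-3-[(trichlorosilyl)oxy]propanoate | COC(=O)C[C@H](O[Si](Cl)(Cl)Cl)c1ccc(OC(C)(C)C=C)c(OC)c1 | intermediate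
7 | methyl (3S)-3-hydroxy-3-{3-methoxy-4-[(2-methylbut-3-en-2-yl)oxy]phenyl}propanoate | COC(=O)C[C@H](O)c1ccc(OC(C)(C)C=C)c(OC)c1 | intermediate
8 | methyltriphenylphosphonium bromide | C[P+](c1ccccc1)(c1ccccc1)c1ccccc1.[Br-] | starting material
9 | methylenetriphenylphosphorane | C=P(c1ccccc1)(c1ccccc1)c1ccccc1 | intermediate
10 | (4S)-4-hydroxy-4-{3-methoxy-4-[(2-methylbut-3-en-2-yl)oxy]phenyl}-1-(triphenyl-λ5-phosphanylidene)butan-2-one | O=C(C[C@H](O)c1ccc(OC(C)(C)C=C)c(OC)c1)C=P(c1ccccc1)(c1ccccc1)c1ccccc1 | intermediate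
11 | di-tert-butyl 3-oxopentanedioate | CC(C)(C)OC(=O)CC(=O)CC(=O)OC(C)(C)C | starting material
12 | 1-bromo-3-methylbut-2-ene | CC(C)=CCBr | starting material
13 | di-tert-butyl 2,4-bis(3-methylbut-2-en-1-yl)-3-oxopentanedioate | CC(C)=CCC(C(=O)OC(C)(C)C)C(=O)C(CC=C(C)C)C(=O)OC(C)(C)C | intermediate
14 | tert-butyl 5-methyl-2-[5-methyl-2-(oxomethylidene)hex-4-enoyl]hex-4-enoate | O=C=C(CC=C(C)C)C(=O)C(CC=C(C)C)C(=O)OC(C)(C)C | intermediate
15 | 1-tert-butyl 5-[(1S)-1-{3-methoxy-4-[(2-methylbut-3-en-2-yl)oxy]phenyl}-3-oxo-4-(triphenyl-λ5-phosphanylidene)butyl] 2,4-bis(3-methylbut-2-en-1-yl)-3-oxopentanedioate | CC(C)=CCC(C(=O)OC(C)(C)C)C(=O)C(CC=C(C)C)C(=O)O[C@@H](CC(=O)C=P(c1ccccc1)(c1ccccc1)c1ccccc1)c1ccc(OC(C)(C)C=C)c(OC)c1 | intermediate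
16 | tert-butyl 4-[(2S)-2-{3-methoxy-4-[(2-methylbut-3-en-2-yl)oxy]phenyl}-4-oxo-3,4-dihydro-2H-pyran-6-yl]-7-methyl-2-(3-methylbut-2-en-1-yl)-3-oxooct-6-enoate | CC(C)=CCC(C(=O)OC(C)(C)C)C(=O)C(CC=C(C)C)C1=CC(=O)C[C@@H](c2ccc(OC(C)(C)C=C)c(OC)c2)O1 | intermediate
17 | 4-[(2S)-2-{3-methoxy-4-[(2-methylbut-3-en-2-yl)oxy]phenyl}-4-oxo-3,4-dihydro-2H-pyran-6-yl]-7-methyl-2-(3-methylbut-2-en-1-yl)octa-1,6-diene-1,3-dione | O=C=C(CC=C(C)C)C(=O)C(CC=C(C)C)C1=CC(=O)C[C@@H](c2ccc(OC(C)(C)C=C)c(OC)c2)O1 | intermediate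
18 | (2S)-5,7-dihydroxy-2-{3-methoxy-4-[(2-methylbut-3-en-2-yl)oxy]phenyl}-6,8-bis(3-methylbut-2-en-1-yl)-2,3-dihydro-4H-chromen-4-one | COc1cc([C@@H]2CC(=O)c3c(O)c(CC=C(C)C)c(O)c(CC=C(C)C)c3O2)ccc1OC(C)(C)C=C | intermediate
19 | (2S)-5,7-dihydroxy-2-[4-hydroxy-3-methoxy-5-(3-methylbut-2-en-1-yl)phenyl]-6,8-bis(3-methylbut-2-en-1-yl)-2,3-dihydro-4H-chromen-4-one (CNP0235424.1) | COc1cc([C@@H]2CC(=O)c3c(O)c(CC=C(C)C)c(O)c(CC=C(C)C)c3O2)cc(CC=C(C)C)c1O | target

## Step count and risks

Total step count: 6. Longest linear sequence: 5 (steps 1, 2, 3, 4, 6).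

**Risk 1 (step 6).**
- The ylide carbon of 10 may be C-acylated by 14 to give an inert diacyl ylide.
- 14 may close on its own ester oxygen to give a pyranone.
- The mildly basic ylide at 140 °C may erode the ee of 19 by retro-oxa-Michael opening.

The fallback replaces the ketene/Wittig union by a polyanion Claisen condensation and an acid cyclodehydration. It sets out from 7 and comes back at 16. tert-Butyl acetoacetate is converted into its dilithio dianion (lithium diisopropylamide, 2.1 equiv). It is then alkylated in one flask with 12, first at the γ- and then at the α-carbon, to give tert-butyl 7-methyl-2-(3-methylbut-2-en-1-yl)-3-oxooct-6-enoate F1. The dianion of this ester is acetylated at C4 with N-methoxy-N-methylacetamide to give tert-butyl 2,4-bis(3-methylbut-2-en-1-yl)-3,5-dioxohexanoate F2. Its trianion (lithium diisopropylamide, 3.3 equiv, used in twofold excess) is acylated at the terminal methyl carbon by the lithium alkoxide of 7. This gives open-chain tert-butyl (9S)-9-hydroxy-9-{3-methoxy-4-[(2-methylbut-3-en-2-yl)oxy]phenyl}-2,4-bis(3-methylbut-2-en-1-yl)-3,5,7-trioxononanoate F3. Catalytic pyridinium p-toluenesulfonate in toluene at 50 °C closes the δ-hydroxy-β-diketone to 16 by hemiketalisation and dehydration. Raising the bath to 140 °C carries 16 through 17 and 18 to 19 in the same flask.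

**Risk 2 (step 4).**
- An aliphatic methyl ester bearing a β-alkoxide may be acylated only sluggishly by 9.
- Any retro-aldol aldehyde would be lost to methylenation.

The fallback builds the ylide from a halomethyl ketone. It sets out from 7 and comes back at 10. Chloromethyllithium (ICH2Cl, MeLi·LiBr, THF, −78 °C, excess) converts 7 into (4S)-1-chloro-4-hydroxy-4-{3-methoxy-4-[(2-methylbut-3-en-2-yl)oxy]phenyl}butan-2-one F4. PPh3 in MeCN at 40 °C then gives [(4S)-4-hydroxy-4-{3-methoxy-4-[(2-methylbut-3-en-2-yl)oxy]phenyl}-2-oxobutyl]triphenylphosphonium chloride F5. Shaking with aqueous Na2CO3 and CH2Cl2 liberates 10.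

**Risk 3 (step 3).**
- The electron-rich aldehyde may give an insufficient ee.
- The activated chlorosilane may attack the tertiary allyl ether.

The fallback swaps catalytic induction for a resolution. It sets out from 4 and comes back at 7. A Reformatsky reaction (Zn, methyl bromoacetate, THF, 40 °C) gives racemic methyl 3-hydroxy-3-{3-methoxy-4-[(2-methylbut-3-en-2-yl)oxy]phenyl}propanoate F6. Burkholderia cepacia lipase with vinyl acetate in i-Pr2O at 35 °C, run to about 52% conversion, acetylates the (R)-alcohol. This gives methyl (3R)-3-acetoxy-3-{3-methoxy-4-[(2-methylbut-3-en-2-yl)oxy]phenyl}propanoate F7. It is removed by chromatography from the unreacted (S)-alcohol 7.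

## Further compounds

F1 | step 6 | tert-butyl 7-methyl-2-(3-methylbut-2-en-1-yl)-3-oxooct-6-enoate | CC(C)=CCCC(=O)C(CC=C(C)C)C(=O)OC(C)(C)C
F2 | step 6 | tert-butyl 2,4-bis(3-methylbut-2-en-1-yl)-3,5-dioxohexanoate | CC(=O)C(CC=C(C)C)C(=O)C(CC=C(C)C)C(=O)OC(C)(C)C
F3 | step 6 | tert-butyl (9S)-9-hydroxy-9-{3-methoxy-4-[(2-methylbut-3-en-2-yl)oxy]phenyl}-2,4-bis(3-methylbut-2-en-1-yl)-3,5,7-trioxononanoate | CC(C)=CCC(C(=O)OC(C)(C)C)C(=O)C(CC=C(C)C)C(=O)CC(=O)C[C@H](O)c1ccc(OC(C)(C)C=C)c(OC)c1
F4 | step 4 | (4S)-1-chloro-4-hydroxy-4-{3-methoxy-4-[(2-methylbut-3-en-2-yl)oxy]phenyl}butan-2-one | ClCC(=O)C[C@H](O)c1ccc(OC(C)(C)C=C)c(OC)c1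
F5 | step 4 | [(4S)-4-hydroxy-4-{3-methoxy-4-[(2-methylbut-3-en-2-yl)oxy]phenyl}-2-oxobutyl]triphenylphosphonium chloride | O=C(C[C@H](O)c1ccc(OC(C)(C)C=C)c(OC)c1)C[P+](c1ccccc1)(c1ccccc1)c1ccccc1.[Cl-]
F6 | step 3 | racemic methyl 3-hydroxy-3-{3-methoxy-4-[(2-methylbut-3-en-2-yl)oxy]phenyl}propanoate | COC(=O)CC(O)c1ccc(OC(C)(C)C=C)c(OC)c1
F7 | step 3 | methyl (3R)-3-acetoxy-3-{3-methoxy-4-[(2-methylbut-3-en-2-yl)oxy]phenyl}propanoate | COC(=O)C[C@@H](OC(C)=O)c1ccc(OC(C)(C)C=C)c(OC)c1
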